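The leftover in the spring run was a gap: at 80.0 s the flask held 90% of the charge as X and 2% as E, so 10.0% had not become X. The noon run, charged with twice as much E, left a gap of 22.0%.

all flasks: G 6.7 mM (held)

| flask | E | remark | time |
|---|---|---|---|
| spring | 0.034 M | run made earlier |  |
| noon | 0.075 M | run made earlier |  |
| flask | 0.050 M |  | 2.0 min |

| run | time / s | X / % | E / % |
|---|---|---|---|
| spring | 10.0 | 34 | 3 |
| spring | 12.0 | 40 | 0 |
| spring | 30.0 | 73 | 1 |
| spring | 80.0 | 90 | 2 |
| noon | 20.0 | 47 | 0 |
| noon | 40.0 | 66 | 0 |
| noon | 50.0 | 74 | 0 |
| noon | 80.0 | 78 | 0 |

(readings scatter by 2 percentage points)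

1. amount of X at 2.0 min, in percent of the E charged
2. the change that raises the amount of X at 2.0 min, in percent of the E charged most ("none" if none brings more than 2 percentage points) (green / blue / none)
3. amount of X at 2.0 min, in percent of the E charged, after blue

- green: doubling the transfer coefficient of G, all else as stated
- blue: doubling the saturation concentration of G, all else as stated

- what was read earlier has a scatter of 2 percentage points, one standard deviation
- at the start none of G is in solution

First I checked, on the noon run, that the last reading stood near the end of the rise. Taking noon's last reading as its end, the distance to it shrank from 31 percentage points to 12 points between 20.0 s and 40.0 s, which reads as a first-order rate constant of 0.0475 s⁻¹. At 80.0 s that leaves 2.24% of the rise to come, beside a scatter of 2 points, and at 2.0 min it leaves 0.335%.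

So I reckoned with the loss per molar, λ, the share of the charge that never becomes X divided by the starting [E]. Spring gave 2.94 M⁻¹ and noon 2.93 M⁻¹, so I used 2.94 M⁻¹. For [E] = 0.050 M, my reckoning gave 85.3% of X. Both runs held G at one level, so λ gave me no number for green or blue.

The forecast differed from my figure, with 87% of X. It chose blue and expected 93% after it, on the ground that “Doubling saturation doubles trapping”, the taking up of G by an intermediate.

The flask gave 85.0% of X, and 91.1% after blue, which gained 6.1 points against 3.8 points for green.

    E + Z → D (k = 208 M⁻¹ s⁻¹)
    D → X (k = 0.0572 s⁻¹)
    E + D → L (k = 2.09 M⁻¹ s⁻¹)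
    G ⇌ Z, rate k4*(csat - [Z]) (kL = 2.24 s⁻¹)

With E as charged, the pseudo-first-order loss of D to L had a half-life of 0.11 min, shorter than the 0.20 min of D → X. By 0.0377 min the path to X already ran 1.2 times the path to L, and L stood at 14.9% at 0.200 min, with E at 0%, and at 14.9% at 2.00 min.

For the neighbour flask at 0.20 M of E, λ gave 41.2% of X. That flask gave 43.5%.

Readings and results were generated by integration for substances that don't exist; noise was put on by code.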